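**Retrosynthetic overview**

1. Feature: the C8 ketone, the Z C7=C11 double bond and the C12 hydroxymethyl cis to C8 are one oxidatively opened 3-methylfuran (O–C8=C7–C11=C12). The C9 carbinol of ring B is then a furfuryl alcohol.
2. Target ⇒ (desilylation, C12 aldehyde reduction, NBS opening of the furan) ⇒ 3α-acyloxy-10βH-furanoeremophilan-9β-ol.
3. Key disconnection C8–C9: ring B (C5–C6–C7–C8–C9–C10) is closed by Me2AlCl-mediated attack of furan C8 on the C9 aldehyde of a monocyclic ring A precursor.
4. Precursor ⇒ 3β-hydroxy aldehyde + trienoic acid (Mitsunobu, inversion at C3). C10 is set by equilibration, C5 by enolate alkylation with 3-(bromomethyl)-4-methylfuran, C4 by conjugate reduction, C3 by asymmetric α'-hydroxylation of the vinylogous ester of 2-methylcyclohexane-1,3-dione.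
5. Ring order: ring A (from the dione) → furan (brought in intact) → ring B (key step); the furan is opened afterwards.

Key step: step 18

Remark: eremophilane numbering and α/β (C5 methyl = β) are used for ring atoms; the C3 oxygen is deliberately carried as the 3β epimer (S, cis to the C4 methyl) from step 7 to step 14 and becomes 3α (R) in step 17; the sense of induction of the oxaziridine (step 7) and the position of the C10 equilibrium (step 13) are predictions to be checked on first runs.

**Route**

Step 1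
Reactants: 1 diethyl furan-3,4-dicarboxylate
Product: 3 4-(ethoxycarbonyl)furan-3-carboxylic acid, via potassium carboxylate 2 (not isolated)
Conditions: KOH (1.0 equiv), EtOH, 0 °C → rt; then aq. HCl
Reagents that add atoms: potassium hydroxide, [K+].[OH-]
Why: Half-saponification of a symmetric diester, in which one equivalent of hydroxide cleaves one ester and the carboxylate salt that separates from ethanol resists a second hydrolysis.

Step 2
Reactants: 3 4-(ethoxycarbonyl)furan-3-carboxylic acid
Product: 4 ethyl 4-(hydroxymethyl)furan-3-carboxylate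
Conditions: BH3·SMe2, THF, 0 °C → rt; MeOH quench
Reagents that add atoms: none
Why: Borane reduces the carboxylic acid chemoselectively (through the acyloxyborane) and leaves the ester and the deactivated furan untouched.

Step 3
Reactants: 4 ethyl 4-(hydroxymethyl)furan-3-carboxylate
Product: 5 ethyl 4-(bromomethyl)furan-3-carboxylate
Conditions: CBr4, PPh3, CH2Cl2, 0 °C
Reagents that add atoms: tetrabromomethane, BrC(Br)(Br)Br
Why: Appel bromination converts the primary furylmethyl alcohol into the bromide under neutral conditions that the ester-deactivated furan tolerates.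

Step 4
Reactants: 5 ethyl 4-(bromomethyl)furan-3-carboxylate
Product: 6 (4-methylfuran-3-yl)methanol
Conditions: LiBHEt3 (excess), THF, −78 → 0 °C; aq. NH4Cl
Reagents that add atoms: none
Why: LiBHEt3 is a very fast SN2 hydride donor, so it first replaces the furylmethyl bromide by hydrogen (creating the future C13 methyl) and then reduces the ester to the primary alcohol in the same flask.

Step 5
Reactants: 6 (4-methylfuran-3-yl)methanol
Product: 7 3-(bromomethyl)-4-methylfuran
Conditions: PBr3, pyridine (cat.), Et2O, −10 °C; used at once as a cold solution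
Reagents that add atoms: phosphorus tribromide, BrP(Br)Br
Why: PBr3 bromination of the primary 3-furylmethyl alcohol gives the benzylic-type bromide, which is kept cold and used directly because it ionises easily.

Step 6
Reactants: 8 2-methylcyclohexane-1,3-dione
Product: 9 2-methyl-3-(2-methylpropoxy)cyclohex-2-en-1-one
Conditions: i-BuOH, TsOH·H2O (cat.), benzene, reflux, Dean–Stark
Reagents that add atoms: 2-methylpropan-1-ol, CC(C)CO
Why: Acid-catalysed enol etherification of the cyclic 1,3-dione with azeotropic removal of water gives the vinylogous ester, whose α' carbon can then be deprotonated selectively.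

Step 7
Reactants: 9 2-methyl-3-(2-methylpropoxy)cyclohex-2-en-1-one
Product: 11 (6S)-6-hydroxy-2-methyl-3-(2-methylpropoxy)cyclohex-2-en-1-one, via lithium dienolate 10 (not isolated)
Conditions: LiN(i-Pr)2, THF, −78 °C; then (camphorsulfonyl)oxaziridine (enantiomer giving 6S; the (−)-(2S,8aR) reagent assumed), −78 °C; aq. NH4Cl
Reagents that add atoms: (camphorsulfonyl)oxaziridine, CC1(C)C2CCC13CS(=O)(=O)N4OC34C2
Why: Kinetic α' deprotonation gives the cross-conjugated dienolate, and Davis asymmetric enolate hydroxylation with the chiral oxaziridine differentiates its faces and sets the carbinol centre (future C3, here S), any shortfall in enantiomeric purity being removable by crystallisation at this stage.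

Step 8
Reactants: 11 (6S)-6-hydroxy-2-methyl-3-(2-methylpropoxy)cyclohex-2-en-1-one
Product: 12 (6S)-6-{[tert-butyl(dimethyl)silyl]oxy}-2-methyl-3-(2-methylpropoxy)cyclohex-2-en-1-one
Conditions: TBSCl, imidazole, DMF, rt
Reagents that add atoms: tert-butyl(chloro)dimethylsilane, CC(C)(C)[Si](C)(C)Cl
Why: Standard silylation of the secondary α-hydroxy ketone under weakly basic conditions that do not epimerise the carbinol centre.

Step 9
Reactants: 12 (6S)-6-{[tert-butyl(dimethyl)silyl]oxy}-2-methyl-3-(2-methylpropoxy)cyclohex-2-en-1-one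
Product: 14 (4S)-4-{[tert-butyl(dimethyl)silyl]oxy}-2,3-dimethylcyclohex-2-en-1-one, via tertiary carbinol 13 (not isolated)
Conditions: MeLi, CeCl3, THF, −78 °C; then 1 M HCl, THF, 0 °C
Reagents that add atoms: methyllithium, [Li]C; water, O
Why: Stork–Danheiser enone transposition, in which the non-basic MeCeCl2 adds to the vinylogous ester carbonyl without enolising the α-silyloxy stereocentre and dilute acid hydrolyses the enol ether and dehydrates to the transposed 2,3-dimethyl enone.

Step 10
Reactants: 14 (4S)-4-{[tert-butyl(dimethyl)silyl]oxy}-2,3-dimethylcyclohex-2-en-1-one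
Product: 15 tert-butyl{[(1S,2R)-4-{[dimethyl(phenyl)silyl]oxy}-2,3-dimethylcyclohex-3-en-1-yl]oxy}dimethylsilane
Conditions: [(Ph3P)CuH]6 (cat.), PhMe2SiH, toluene, rt
Reagents that add atoms: dimethyl(phenyl)silane, C[SiH](C)c1ccccc1
Why: CuH-catalysed conjugate hydrosilylation delivers hydride to the β carbon (C4) anti to the pseudo-axial γ-silyloxy group, as Me2CuLi adds to 4-silyloxycyclohexenones, so the C4 methyl ends cis to the C3 oxygen and the enolate is trapped regiospecifically; dissolving-metal reduction is avoided because it would expel the γ-oxygen.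

Step 11
Reactants: 15 tert-butyl{[(1S,2R)-4-{[dimethyl(phenyl)silyl]oxy}-2,3-dimethylcyclohex-3-en-1-yl]oxy}dimethylsilane; 7 3-(bromomethyl)-4-methylfuran
Product: 17 (2R,3R,4S)-4-{[tert-butyl(dimethyl)silyl]oxy}-2,3-dimethyl-2-[(4-methylfuran-3-yl)methyl]cyclohexan-1-one, via lithium enolate 16 (not isolated)
Conditions: MeLi, THF, 0 °C; then 7, HMPA, −78 → −20 °C
Reagents that add atoms: none
Why: Methyllithium cleaves the silyl enol ether to the regiodefined tetrasubstituted lithium enolate, which is C-alkylated by the reactive furylmethyl bromide; allylic strain puts the C4 methyl pseudo-axial, so the electrophile enters C5 from the opposite (α) face and the quaternary centre is formed with the cis vicinal dimethyl pattern.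

Step 12
Reactants: 17 (2R,3R,4S)-4-{[tert-butyl(dimethyl)silyl]oxy}-2,3-dimethyl-2-[(4-methylfuran-3-yl)methyl]cyclohexan-1-one
Product: 18 tert-butyl{[(1S,2R,3R)-4-(methoxymethylidene)-2,3-dimethyl-3-[(4-methylfuran-3-yl)methyl]cyclohexyl]oxy}dimethylsilane (E/Z mixture)
Conditions: Ph3P(CH2OMe)Cl, KN(SiMe3)2, THF, 0 °C; then 17, 0 → 45 °C
Reagents that add atoms: (methoxymethyl)triphenylphosphonium chloride, COC[P+](c1ccccc1)(c1ccccc1)c1ccccc1.[Cl-]
Why: Wittig methoxymethylenation adds the C9 carbon to the hindered C10 ketone with an excess of the small reactive ylide, the enol ether geometry being irrelevant.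

Step 13
Reactants: 18 tert-butyl{[(1S,2R,3R)-4-(methoxymethylidene)-2,3-dimethyl-3-[(4-methylfuran-3-yl)methyl]cyclohexyl]oxy}dimethylsilane
Product: 20 (1S,2R,3R,4S)-4-{[tert-butyl(dimethyl)silyl]oxy}-2,3-dimethyl-2-[(4-methylfuran-3-yl)methyl]cyclohexane-1-carbaldehyde, via 10-epi aldehyde 19 (not isolated)
Conditions: Cl3CCO2H, CH2Cl2/H2O, 0 °C → rt; then DBU (cat.), CH2Cl2, rt; chromatography, minor epimer recycled
Reagents that add atoms: water, O
Why: Enol ether hydrolysis (kinetic protonation of C10 from the less hindered face should give mainly 19) is followed by base-mediated epimerisation of the aldehyde: with the 3β-silyloxy, 4β-methyl and 5β-methyl groups all cis, ring A prefers the chair with the silyloxy and C5 methyl equatorial and the C4 methyl and furylmethyl axial, and only the α-formyl epimer 20 is equatorial in that chair (the β epimer is 1,3-diaxial to the C4 methyl or must flip to a chair with the silyloxy and C5 methyl syn-diaxial), so thermodynamic control should set C10 with the formyl cis to the furylmethyl group.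

Step 14
Reactants: 20 (1S,2R,3R,4S)-4-{[tert-butyl(dimethyl)silyl]oxy}-2,3-dimethyl-2-[(4-methylfuran-3-yl)methyl]cyclohexane-1-carbaldehyde
Product: 21 (1S,2R,3R,4S)-4-hydroxy-2,3-dimethyl-2-[(4-methylfuran-3-yl)methyl]cyclohexane-1-carbaldehyde
Conditions: HF·pyridine, pyridine, THF, 0 °C → rt
Reagents that add atoms: none
Why: Buffered HF·pyridine cleaves the secondary silyl ether under non-basic conditions that neither epimerise the aldehyde nor harm the furan, and the trans-1,4 hydroxy aldehyde cannot form a lactol.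

Step 15
Reactants: 22 (E)-non-3-en-2-one; 23 triethyl (E)-4-phosphonocrotonate
Product: 25 ethyl (2E,4E,6E)-5-methyldodeca-2,4,6-trienoate, via lithiated phosphonate 24 (not isolated)
Conditions: LiN(SiMe3)2, THF, −78 °C; then 22, −78 °C → rt; then I2 (cat.), hexane, daylight
Reagents that add atoms: none
Why: Vinylogous Horner–Wadsworth–Emmons olefination of the methyl ketone with the γ-phosphonocrotonate anion builds C1–C5 of the trienoate in one step, and iodine-catalysed equilibration converges the E/Z mixture at the new C4=C5 bond on the all-E isomer.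

Step 16
Reactants: 25 ethyl (2E,4E,6E)-5-methyldodeca-2,4,6-trienoate
Product: 27 (2E,4E,6E)-5-methyldodeca-2,4,6-trienoic acid, via lithium carboxylate 26 (not isolated)
Conditions: LiOH, THF/MeOH/H2O, rt; then aq. HCl
Reagents that add atoms: lithium hydroxide, [Li+].[OH-]
Why: Saponification of the unhindered ethyl ester gives the crystalline trienoic acid without touching the triene geometry.

Step 17
Reactants: 21 (1S,2R,3R,4S)-4-hydroxy-2,3-dimethyl-2-[(4-methylfuran-3-yl)methyl]cyclohexane-1-carbaldehyde; 27 (2E,4E,6E)-5-methyldodeca-2,4,6-trienoic acid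
Product: 28 (1R,2R,3R,4S)-4-formyl-2,3-dimethyl-3-[(4-methylfuran-3-yl)methyl]cyclohexyl (2E,4E,6E)-5-methyldodeca-2,4,6-trienoate
Conditions: PPh3, DIAD, toluene, 0 °C → rt
Reagents that add atoms: none
Why: Mitsunobu esterification, in which the carboxylate displaces the 3β-alkoxyphosphonium group with inversion, attaches the trienoate and turns the temporary 3β configuration into the required 3α one under neutral conditions that leave the epimerisable aldehyde alone.

Step 18
Reactants: 28 (1R,2R,3R,4S)-4-formyl-2,3-dimethyl-3-[(4-methylfuran-3-yl)methyl]cyclohexyl (2E,4E,6E)-5-methyldodeca-2,4,6-trienoate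
Product: 30 3α-[(2E,4E,6E)-5-methyldodeca-2,4,6-trienoyloxy]-10βH-furanoeremophilan-9β-ol, via aluminium alkoxide 29 (not isolated)
Conditions: Me2AlCl (2.5 equiv), CH2Cl2 (high dilution), −78 °C; quench at −78 °C with Et3N, then aq. potassium sodium tartrate
Reagents that add atoms: none
Why: Me2AlCl binds the C9 aldehyde oxygen and the furan, tethered through C6 to C5, attacks the activated carbonyl carbon with its free α carbon C8 in an intramolecular electrophilic aromatic substitution; loss of the C8 proton rearomatises the ring, and the proton is consumed by an Al–CH3 bond as methane, leaving the chloro(methyl)aluminium alkoxide 29, which should not ionise at −78 °C. The closest known reaction type is the Lewis-acid-mediated Friedel–Crafts hydroxyalkylation of furans by tethered aldehydes to give fused furfuryl alcohols. Ring B is closed by a 6-exo-trig attack on the carbonyl, the furan C7=C8 bond ending inside the new six-membered ring. The only new stereocentre, C9, is controlled by ring A: in the chair with the 3α-ester, C4 methyl and furylmethyl group equatorial and the C5 methyl and formyl group axial, the half-chair transition state places the bulky aluminium-bound oxygen pseudo-equatorial on the H10 side, because the pseudo-axial position is 1,3-diaxial to the C5–C4 bond, and this gives the 9β alcohol with the cis ring fusion fixed in step 13. Regioselectivity is secured by the tether, since only C8 and not C12 can reach C9 in a six-membered ring, and chemoselectivity by the low temperature and the proton-scavenging Lewis acid, which spare the trienoate and the acid-sensitive furfuryl oxygen.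

Step 19
Reactants: 30 3α-[(2E,4E,6E)-5-methyldodeca-2,4,6-trienoyloxy]-10βH-furanoeremophilan-9β-ol
Product: 31 3α-[(2E,4E,6E)-5-methyldodeca-2,4,6-trienoyloxy]-9β-(triethylsilyloxy)-10βH-furanoeremophilane
Conditions: TESCl, imidazole, DMAP (cat.), CH2Cl2, 0 °C
Reagents that add atoms: chloro(triethyl)silane, CC[Si](Cl)(CC)CC
Why: Silylation of the only free hydroxyl protects the furfuryl position against ionisation during the oxidation and blocks hydroxyl-assisted reduction of the later C8 ketone.

Step 20
Reactants: 31 3α-[(2E,4E,6E)-5-methyldodeca-2,4,6-trienoyloxy]-9β-(triethylsilyloxy)-10βH-furanoeremophilane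
Product: 32 (7(11)Z)-8,12-dioxo-9β-(triethylsilyloxy)-10βH-eremophil-7(11)-en-3α-yl (2E,4E,6E)-5-methyldodeca-2,4,6-trienoate
Conditions: NBS (1.05 equiv), NaHCO3, THF/H2O, −20 °C, dark; crude product used at once
Reagents that add atoms: water, O
Why: Oxidative furan opening by NBS in buffered aqueous medium (bromination at the free α carbon C12, addition of water at C8, loss of HBr) turns the furan into the cis-enedione, so the C8 ketone and the C12 aldehyde are held Z across C7=C11; the electron-rich trialkylfuran should react far faster than the ester-deactivated triene.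

Step 21
Reactants: 32 (7(11)Z)-8,12-dioxo-9β-(triethylsilyloxy)-10βH-eremophil-7(11)-en-3α-yl (2E,4E,6E)-5-methyldodeca-2,4,6-trienoate
Product: 33 (7(11)Z)-12-hydroxy-8-oxo-9β-(triethylsilyloxy)-10βH-eremophil-7(11)-en-3α-yl (2E,4E,6E)-5-methyldodeca-2,4,6-trienoate
Conditions: NaBH4 (limiting), CH2Cl2/EtOH, −78 °C; pH 7 buffer
Reagents that add atoms: none
Why: Chemoselective low-temperature borohydride 1,2-reduction, in which the aldehyde is reduced much faster than the hindered, α-silyloxy-substituted conjugated ketone and the esters, gives the C12 alcohol with the Z geometry unchanged.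

Step 22
Reactants: 33 (7(11)Z)-12-hydroxy-8-oxo-9β-(triethylsilyloxy)-10βH-eremophil-7(11)-en-3α-yl (2E,4E,6E)-5-methyldodeca-2,4,6-trienoate
Product: 34 (7(11)Z)-9β,12-dihydroxy-8-oxo-10βH-eremophil-7(11)-en-3α-yl (2E,4E,6E)-5-methyldodeca-2,4,6-trienoate (CNP0226738.1)
Conditions: HF·pyridine, pyridine (excess), THF, 0 °C; solid NaHCO3 quench
Reagents that add atoms: none
Why: Pyridine-buffered fluoride cleaves the triethylsilyl ether under conditions mild enough to avoid acid-catalysed cyclodehydration of the Z-γ-hydroxy enone back to the furan and base-induced damage to the α-ketol and the ester.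

**Compound list**

1 | diethyl furan-3,4-dicarboxylate | CCOC(=O)c1cocc1C(=O)OCC | starting material
2 | potassium 4-(ethoxycarbonyl)furan-3-carboxylate | [K+].CCOC(=O)c1cocc1C(=O)[O-] | intermediate
3 | 4-(ethoxycarbonyl)furan-3-carboxylic acid | CCOC(=O)c1cocc1C(=O)O | intermediate
4 | ethyl 4-(hydroxymethyl)furan-3-carboxylate | CCOC(=O)c1cocc1CO | intermediate
5 | ethyl 4-(bromomethyl)furan-3-carboxylate | CCOC(=O)c1cocc1CBr | intermediate
6 | (4-methylfuran-3-yl)methanol | Cc1cocc1CO | intermediate
7 | 3-(bromomethyl)-4-methylfuran | Cc1cocc1CBr | intermediate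
8 | 2-methylcyclohexane-1,3-dione | CC1C(=O)CCCC1=O | starting material
9 | 2-methyl-3-(2-methylpropoxy)cyclohex-2-en-1-one | CC1=C(OCC(C)C)CCCC1=O | intermediate
10 | lithium 6-methyl-5-(2-methylpropoxy)cyclohexa-1,5-dien-1-olate | CC1=C(OCC(C)C)CCC=C1O[Li] | intermediate
11 | (6S)-6-hydroxy-2-methyl-3-(2-methylpropoxy)cyclohex-2-en-1-one | O[C@H]1CCC(OCC(C)C)=C(C)C1=O | intermediate
12 | (6S)-6-{[tert-butyl(dimethyl)silyl]oxy}-2-methyl-3-(2-methylpropoxy)cyclohex-2-en-1-one | CC(C)(C)[Si](C)(C)O[C@H]1CCC(OCC(C)C)=C(C)C1=O | intermediate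
13 | (6S)-6-{[tert-butyl(dimethyl)silyl]oxy}-1,2-dimethyl-3-(2-methylpropoxy)cyclohex-2-en-1-ol (both C1 epimers) | CC(C)(C)[Si](C)(C)O[C@H]1CCC(OCC(C)C)=C(C)C1(C)O | intermediate
14 | (4S)-4-{[tert-butyl(dimethyl)silyl]oxy}-2,3-dimethylcyclohex-2-en-1-one | CC(C)(C)[Si](C)(C)O[C@H]1CCC(=O)C(C)=C1C | intermediate
15 | tert-butyl{[(1S,2R)-4-{[dimethyl(phenyl)silyl]oxy}-2,3-dimethylcyclohex-3-en-1-yl]oxy}dimethylsilane | CC(C)(C)[Si](C)(C)O[C@H]1CCC(O[Si](C)(C)c2ccccc2)=C(C)[C@H]1C | intermediate
16 | lithium (3R,4S)-4-{[tert-butyl(dimethyl)silyl]oxy}-2,3-dimethylcyclohex-1-en-1-olate | CC(C)(C)[Si](C)(C)O[C@H]1CCC(O[Li])=C(C)[C@H]1C | intermediate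
17 | (2R,3R,4S)-4-{[tert-butyl(dimethyl)silyl]oxy}-2,3-dimethyl-2-[(4-methylfuran-3-yl)methyl]cyclohexan-1-one | CC(C)(C)[Si](C)(C)O[C@H]1CCC(=O)[C@](C)(Cc2cocc2C)[C@H]1C | intermediate
18 | tert-butyl{[(1S,2R,3R)-4-(methoxymethylidene)-2,3-dimethyl-3-[(4-methylfuran-3-yl)methyl]cyclohexyl]oxy}dimethylsilane (E/Z mixture) | CC(C)(C)[Si](C)(C)O[C@H]1CCC(=COC)[C@](C)(Cc2cocc2C)[C@H]1C | intermediate
19 | (1R,2R,3R,4S)-4-{[tert-butyl(dimethyl)silyl]oxy}-2,3-dimethyl-2-[(4-methylfuran-3-yl)methyl]cyclohexane-1-carbaldehyde (formyl trans to furylmethyl) | CC(C)(C)[Si](C)(C)O[C@H]1CC[C@@H](C=O)[C@](C)(Cc2cocc2C)[C@H]1C | intermediate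
20 | (1S,2R,3R,4S)-4-{[tert-butyl(dimethyl)silyl]oxy}-2,3-dimethyl-2-[(4-methylfuran-3-yl)methyl]cyclohexane-1-carbaldehyde (formyl cis to furylmethyl) | CC(C)(C)[Si](C)(C)O[C@H]1CC[C@H](C=O)[C@](C)(Cc2cocc2C)[C@H]1C | intermediate
21 | (1S,2R,3R,4S)-4-hydroxy-2,3-dimethyl-2-[(4-methylfuran-3-yl)methyl]cyclohexane-1-carbaldehyde | O[C@H]1CC[C@H](C=O)[C@](C)(Cc2cocc2C)[C@H]1C | intermediate
22 | (E)-non-3-en-2-one | CCCCC/C=C/C(C)=O | starting material
23 | triethyl (E)-4-phosphonocrotonate | CCOC(=O)/C=C/CP(=O)(OCC)OCC | starting material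
24 | lithiated triethyl 4-phosphonocrotonate | [Li+].CCOC(=O)/C=C/[CH-]P(=O)(OCC)OCC | intermediate
25 | ethyl (2E,4E,6E)-5-methyldodeca-2,4,6-trienoate | CCCCC/C=C/C(C)=C/C=C/C(=O)OCC | intermediate
26 | lithium (2E,4E,6E)-5-methyldodeca-2,4,6-trienoate | [Li+].CCCCC/C=C/C(C)=C/C=C/C(=O)[O-] | intermediate
27 | (2E,4E,6E)-5-methyldodeca-2,4,6-trienoic acid | CCCCC/C=C/C(C)=C/C=C/C(=O)O | intermediate
28 | (1R,2R,3R,4S)-4-formyl-2,3-dimethyl-3-[(4-methylfuran-3-yl)methyl]cyclohexyl (2E,4E,6E)-5-methyldodeca-2,4,6-trienoate (3α-acyloxy-8,9-seco-furanoeremophilan-9-al) | CCCCC/C=C/C(C)=C/C=C/C(=O)O[C@@H]1CC[C@H](C=O)[C@](C)(Cc2cocc2C)[C@H]1C | intermediate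
29 | chloro(methyl)aluminium 9β-alkoxide of 30 | CCCCC/C=C/C(C)=C/C=C/C(=O)O[C@@H]1CC[C@@H]2[C@@H](O[Al](C)Cl)c3occ(C)c3C[C@]2(C)[C@H]1C | intermediate
30 | 3α-[(2E,4E,6E)-5-methyldodeca-2,4,6-trienoyloxy]-10βH-furanoeremophilan-9β-ol (3R,4R,5R,9R,10S) | CCCCC/C=C/C(C)=C/C=C/C(=O)O[C@@H]1CC[C@@H]2[C@@H](O)c3occ(C)c3C[C@]2(C)[C@H]1C | intermediate
31 | 3α-[(2E,4E,6E)-5-methyldodeca-2,4,6-trienoyloxy]-9β-(triethylsilyloxy)-10βH-furanoeremophilane | CCCCC/C=C/C(C)=C/C=C/C(=O)O[C@@H]1CC[C@@H]2[C@@H](O[Si](CC)(CC)CC)c3occ(C)c3C[C@]2(C)[C@H]1C | intermediate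
32 | (7(11)Z)-8,12-dioxo-9β-(triethylsilyloxy)-10βH-eremophil-7(11)-en-3α-yl (2E,4E,6E)-5-methyldodeca-2,4,6-trienoate | CCCCC/C=C/C(C)=C/C=C/C(=O)O[C@@H]1CC[C@@H]2[C@@H](O[Si](CC)(CC)CC)C(=O)/C(=C(/C)C=O)C[C@]2(C)[C@H]1C | intermediate
33 | (7(11)Z)-12-hydroxy-8-oxo-9β-(triethylsilyloxy)-10βH-eremophil-7(11)-en-3α-yl (2E,4E,6E)-5-methyldodeca-2,4,6-trienoate | CCCCC/C=C/C(C)=C/C=C/C(=O)O[C@@H]1CC[C@@H]2[C@@H](O[Si](CC)(CC)CC)C(=O)/C(=C(/C)CO)C[C@]2(C)[C@H]1C | intermediate
34 | (7(11)Z)-9β,12-dihydroxy-8-oxo-10βH-eremophil-7(11)-en-3α-yl (2E,4E,6E)-5-methyldodeca-2,4,6-trienoate (3R,4R,5R,9R,10S) | CCCCC/C=C/C(C)=C/C=C/C(=O)O[C@@H]1CC[C@@H]2[C@@H](O)C(=O)/C(=C(/C)CO)C[C@]2(C)[C@H]1C | target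

**Step count**

Total: 22 steps. Longest linear sequence: 15 steps (steps 6–14 and 17–22 from 2-methylcyclohexane-1,3-dione; the furan branch, steps 1–5, 11–14 and 17–22, is equally long).

**The three steps most likely to fail**

The first is step 13, in which C10 is set by equilibration. The conformational bias may be too small, so that the equilibrium does not lie far enough on the side of the α-formyl epimer, or epimerisation may stay incomplete. The fallback for step 13 sets the centre kinetically by hydroxyl-directed hydrogenation; it sets out from ketone 17 and comes back to the route at 21. KN(SiMe3)2 and PhNTf2 (THF, −78 °C) should convert 17 into (4S,5R,6R)-4-{[tert-butyl(dimethyl)silyl]oxy}-5,6-dimethyl-6-[(4-methylfuran-3-yl)methyl]cyclohex-1-en-1-yl trifluoromethanesulfonate F1 as the only enol triflate possible next to the quaternary carbon. Methoxycarbonylation with Pd(OAc)2, PPh3, CO, MeOH and Et3N in DMF should then give methyl (4S,5R,6R)-4-{[tert-butyl(dimethyl)silyl]oxy}-5,6-dimethyl-6-[(4-methylfuran-3-yl)methyl]cyclohex-1-ene-1-carboxylate F2 as the unsaturated ester, and HF·pyridine should free the hydroxyl to give methyl (4S,5R,6R)-4-hydroxy-5,6-dimethyl-6-[(4-methylfuran-3-yl)methyl]cyclohex-1-ene-1-carboxylate F3 as the substrate for directed hydrogenation. Hydrogenation with [Ir(cod)(PCy3)(py)]PF6 (H2, CH2Cl2), directed by the homoallylic 3β-hydroxyl, should add hydrogen to the β face of C1=C10 and give methyl (1S,2R,3R,4S)-4-hydroxy-2,3-dimethyl-2-[(4-methylfuran-3-yl)methyl]cyclohexane-1-carboxylate F4 with the ester cis to the furylmethyl group. Reduction of the ester with i-Bu2AlH (CH2Cl2, −78 °C) to the aldehyde then gives 21.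

The second is step 17, the Mitsunobu inversion at C3. Elimination of the activated oxygen toward C2 or C4 may compete with substitution by the weakly acidic trienoic acid, and the aldehyde may epimerise. The fallback for step 17 separates activation and displacement and masks the aldehyde; it sets out from 21 and comes back to the route at 28. HC(OMe)3, PPTS and MeOH should give (1S,2R,3R,4S)-4-(dimethoxymethyl)-2,3-dimethyl-3-[(4-methylfuran-3-yl)methyl]cyclohexan-1-ol F5 as the dimethyl acetal, and MsCl with Et3N should turn it into (1S,2R,3R,4S)-4-(dimethoxymethyl)-2,3-dimethyl-3-[(4-methylfuran-3-yl)methyl]cyclohexyl methanesulfonate F6 as the activated 3β sulfonate. Acid 27 is converted with Cs2CO3 into cesium (2E,4E,6E)-5-methyldodeca-2,4,6-trienoate F7 as the nucleophile, which should displace the sulfonate with inversion (18-crown-6, toluene, 80 °C) to give (1R,2R,3R,4S)-4-(dimethoxymethyl)-2,3-dimethyl-3-[(4-methylfuran-3-yl)methyl]cyclohexyl (2E,4E,6E)-5-methyldodeca-2,4,6-trienoate F8 as the 3α ester. PPTS in wet acetone then unmasks the aldehyde and gives 28.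

The third is step 18, the key ring closure. Facial selectivity at the aldehyde carbon may be poor, and the furfuryl oxygen may be lost in part by ionisation if the quench is not cold. The fallback for step 18 corrects C9 by oxidation and reagent-controlled reduction; it sets out from 28 and comes back to the route at 30. The ring closure is run as in step 18, and the crude mixture of 30 and 3α-[(2E,4E,6E)-5-methyldodeca-2,4,6-trienoyloxy]-10βH-furanoeremophilan-9α-ol F9 as its C9 epimer is oxidised with MnO2 (CH2Cl2, rt), which should convert both furfuryl alcohols into 3α-[(2E,4E,6E)-5-methyldodeca-2,4,6-trienoyloxy]-10βH-furanoeremophilan-9-one F10 as a single furyl ketone. Asymmetric transfer hydrogenation (Noyori type) with RuCl(p-cymene)[(R,R)-TsDPEN] and HCO2H/Et3N, the catalyst antipode expected to give the 9R carbinol by analogy with aryl alkyl ketones, then returns 30. Simple hydride reduction of the ketone is not relied on, because hydride should enter from the face away from the C5–C4 bond and give the 9α alcohol.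

Further compounds
F1 | step 13 | (4S,5R,6R)-4-{[tert-butyl(dimethyl)silyl]oxy}-5,6-dimethyl-6-[(4-methylfuran-3-yl)methyl]cyclohex-1-en-1-yl trifluoromethanesulfonate | CC(C)(C)[Si](C)(C)O[C@H]1CC=C(OS(=O)(=O)C(F)(F)F)[C@](C)(Cc2cocc2C)[C@H]1C
F2 | step 13 | methyl (4S,5R,6R)-4-{[tert-butyl(dimethyl)silyl]oxy}-5,6-dimethyl-6-[(4-methylfuran-3-yl)methyl]cyclohex-1-ene-1-carboxylate | CC(C)(C)[Si](C)(C)O[C@H]1CC=C(C(=O)OC)[C@](C)(Cc2cocc2C)[C@H]1C
F3 | step 13 | methyl (4S,5R,6R)-4-hydroxy-5,6-dimethyl-6-[(4-methylfuran-3-yl)methyl]cyclohex-1-ene-1-carboxylate | O[C@H]1CC=C(C(=O)OC)[C@](C)(Cc2cocc2C)[C@H]1C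
F4 | step 13 | methyl (1S,2R,3R,4S)-4-hydroxy-2,3-dimethyl-2-[(4-methylfuran-3-yl)methyl]cyclohexane-1-carboxylate | O[C@H]1CC[C@H](C(=O)OC)[C@](C)(Cc2cocc2C)[C@H]1C
F5 | step 17 | (1S,2R,3R,4S)-4-(dimethoxymethyl)-2,3-dimethyl-3-[(4-methylfuran-3-yl)methyl]cyclohexan-1-ol | O[C@H]1CC[C@H](C(OC)OC)[C@](C)(Cc2cocc2C)[C@H]1C
F6 | step 17 | (1S,2R,3R,4S)-4-(dimethoxymethyl)-2,3-dimethyl-3-[(4-methylfuran-3-yl)methyl]cyclohexyl methanesulfonate | CS(=O)(=O)O[C@H]1CC[C@H](C(OC)OC)[C@](C)(Cc2cocc2C)[C@H]1C
F7 | step 17 | cesium (2E,4E,6E)-5-methyldodeca-2,4,6-trienoate | [Cs+].CCCCC/C=C/C(C)=C/C=C/C(=O)[O-]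
F8 | step 17 | (1R,2R,3R,4S)-4-(dimethoxymethyl)-2,3-dimethyl-3-[(4-methylfuran-3-yl)methyl]cyclohexyl (2E,4E,6E)-5-methyldodeca-2,4,6-trienoate | CCCCC/C=C/C(C)=C/C=C/C(=O)O[C@@H]1CC[C@H](C(OC)OC)[C@](C)(Cc2cocc2C)[C@H]1C
F9 | step 18 | 3α-[(2E,4E,6E)-5-methyldodeca-2,4,6-trienoyloxy]-10βH-furanoeremophilan-9α-ol | CCCCC/C=C/C(C)=C/C=C/C(=O)O[C@@H]1CC[C@@H]2[C@H](O)c3occ(C)c3C[C@]2(C)[C@H]1C
F10 | step 18 | 3α-[(2E,4E,6E)-5-methyldodeca-2,4,6-trienoyloxy]-10βH-furanoeremophilan-9-one | CCCCC/C=C/C(C)=C/C=C/C(=O)O[C@@H]1CC[C@@H]2C(=O)c3occ(C)c3C[C@]2(C)[C@H]1C
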